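Numbering used throughout: the ten-membered ring is C1–C10, the lactone carbons are C11 (α), C12 (C=O) and C13 (=CH2), C14 is the methylene on C10, C15 the methyl on C4, and the lactone oxygen sits on C6.

## Analysis of the target

Target 30 is a germacranolide: a ten-membered carbocycle (C1–C10) cis-fused across C6–C7 to an α-methylene-γ-butyrolactone (C11–C13). The ring carries a Z trisubstituted olefin C4=C5, an exocyclic methylene C10=C14, hydroxyls on C1 and C3 and an angelate on O8. There are five stereocentres (1S,3S,6S,7R,8R). C6, C7 and C8 form a contiguous triad: H6 and H7 are cis, and in the C6–C7–C8–C9 zigzag the C11 branch on C7 is anti to both O6 and O8. C1 and C3 form an anti 1,3-diol on the far side of the ring, separated from the triad by sp2 carbons on both sides. The sensitive groups are the α-methylene lactone (Michael acceptor and dipolarophile), the angelate (isomerises to the tiglate under nucleophilic catalysis), the allylic C6–O bond, the 8-hydroxy/6,12-lactone pair (lactone migration) and the two allylic alcohols, whose β-hydroxy enone precursor dehydrates easily. The difficulty is to close a ten-membered ring that holds a Z olefin and to pass stereochemical information from the C6–C8 triad to C3 and C1. The strategy rests on the unit C1(OH)–C2H2–C3(OH) between C10=C14 and C4=C5: it is the retron of a 2-isoxazoline with C1 as the C=N carbon and oxygen on C3, which comes from a C1 nitrile oxide and a C2=C3 vinyl group.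

## Retrosynthetic reasoning

30 to 29: the C1 carbinol is traced back to a C1 ketone. A hydroxyl-directed reduction relays the C3 configuration to C1 and gives the anti diol, so only C3 has to be set when the ring is closed.

29 to 27: the β-hydroxy enone is hidden as an isoxazoline (N–O bond between the C1 nitrogen and the C3 oxygen). Reductive N–O cleavage releases it only two steps from the end, which limits its exposure to dehydration.

27 to 26: C11=C13 is taken back to a β-phenylsulfonyl lactone. This is needed because in the cyclisation precursor a free C11=C13 bond would sit four atoms from the C1 nitrile oxide and would capture it in a fused six-membered closure, far faster than the ten-membered one. A base-induced elimination restores the methylene group after the ring is made.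

26 to 23 (through 25): C1–C2 and O–C3 are cut. This one disconnection opens both the isoxazoline and the ten-membered ring and leads to an open-chain aldoxime on a preformed cis-lactone. The forward step has to macrocyclise in the bridged sense, choose C2=C3 over C4=C5, and attack the correct face of the vinyl group.

23 to 15 (through 22, 21, 20, 19, 16): functional-group changes only. The oxime comes from the C1 alcohol, which is protected as a PMB ether. O8 must be acylated before C1 is oxidised, because a free 8-hydroxyl would close a lactol on the C1 aldehyde. O8 is carried as a silyl ether up to the lactone, because an ester at C8 could be expelled from the allylmetal used in the next disconnection.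

15 to 9 and 12: C6–C7 and O6–C12 are cut. A 2-(alkoxycarbonyl)allylation of dienal 12 with bromide 9, followed by lactonisation, joins the two halves, builds the methylene lactone and sets C6 and C7 relative to C8. Doing this on small fragments puts the triad in place before any ring strain is present.

9 to 6 and 7 (through 8): the C7–C11 bond is a Baylis–Hillman bond between aldehyde 6 and acrylate 7. Bromination with allylic transposition moves the leaving group to C13.

6 to 2 and 3 (through 5 and 4): C8–C9 is cut by a glyoxylate–ene disconnection. One catalytic step sets C8, creates C10=C14 and leaves C1 as a protected allylic alcohol. Ether 2 comes from alcohol 1.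

12 to 10 (through 11): the Z trisubstituted C4=C5 olefin is bought with enynol 10. Only a semihydrogenation and an oxidation are needed.

## Alternatives that were turned down

Alternative 1: The bond cut is C8–C9, formed while a bond of a six-membered ring is broken. In the forward direction an anionic oxy-Cope rearrangement (KH, 18-crown-6) expands a six-membered carbinol by four atoms and gives the ten-membered 4Z,1(10)E-dienone A1, with the C3 and C8 oxygens already in place. On ring formation this is stronger than the chosen route: a concerted ring expansion has no entropic penalty, needs no high dilution and fixes the Z olefin from a ring olefin. Against it for this target, A1 is far from 30 in other respects. C1 has no oxygen and C10 carries a methyl inside an endocyclic olefin, so an allylic oxidation with transposition is needed to reach C1–OH and C10=C14. C7 is a bare methylene, so the three lactone carbons and the C7 stereocentre must be added to a flexible medium-ring enolate. The C6 ketone must then be reduced cis to that new substituent. Each of these steps asks for stereocontrol on a ten-membered ring, and the protecting groups add further steps. The chosen route gives up the easy ring formation but installs both the C1 and C3 oxygens in the ring-closing step and has the lactone and the C6–C8 triad in place beforehand.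

Alternative 2: The bonds cut are O6–C12 and C12–C11. A palladium-catalysed cyclocarbonylation (PdCl2, PPh3, SnCl2, CO) of a C7 ethynyl group with the free C6 hydroxyl would close the methylene lactone last and give A2, the 1,3-bis-silyl ether of 30. On one point it is stronger than the chosen route: the Michael acceptor appears only at the end, so no mask is needed, whereas the chosen route spends two steps on masking. Against it, the disconnection does not address the ten-membered ring, the Z olefin or the anti diol, all of which must already exist in a ring that also holds the ethynyl group cis to the C6 hydroxyl. The angelate and the C10=C14 olefin must survive palladium hydride species, and two silyl ethers must then be removed next to a fresh methylene lactone and an allylic lactone C–O bond. The chosen route solves the ring and the diol in one step and leaves only two mild steps after the methylene lactone is restored.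

Alternative 3: The bond cut is C7–C8. BF3·OEt2 would promote attack of an allylstannane built into a butenolide, through C7, on a tethered C8 aldehyde. This closes the ten-membered ring, creates C7 and C8 and unveils the C11=C13 methylene in A3, the 8-hydroxy lactone with silyl ethers at C1 and C3. It is as strong as the chosen route in bond economy, and stronger in that the methylene lactone is born in the ring closure and the 8-hydroxyl is set free for angeloylation. Against it, both C7 and C8 must be induced across a forming medium ring by C6 and the remote C1 and C3 centres, through an open transition state whose preference is hard to predict. The anti diol and the Z olefin must be built in the open chain first, which adds steps. The C8 aldehyde is β,γ-unsaturated and can slip into conjugation with C10=C14 under a Lewis acid. The chosen route fixes C6, C7 and C8 by fragment chemistry before the ring closes and asks the macrocyclisation for one stereocentre only.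

Key step: step 16

Remarks on the chemistry before the steps:
- The copper bis(oxazoline) glyoxylate–ene catalyst is assumed to follow its usual sense, (S,S)-ligand giving the (S)-hydroxy ester, so the (R,R)-ligand is specified for 4.
- C7 in 8 and C11 in 20 to 26 are formed as epimer mixtures and are drawn without configuration, because both centres become sp2 again.

## Route

Step 1
Reactants: 1 2-methylprop-2-en-1-ol
Product: 2 1-methoxy-4-{[(2-methylprop-2-en-1-yl)oxy]methyl}benzene
Conditions: NaH, 4-methoxybenzyl chloride, Bu4NI (cat.), THF, 0 °C to rt
Reagents that add atoms: 4-methoxybenzyl chloride, COc1ccc(CCl)cc1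
Why: Williamson etherification of a primary allylic alkoxide; the PMB ether protects the future C1 oxygen and is orthogonal to the silyl ether used at O8.

Step 2
Reactants: 2 methallyl PMB ether; 3 ethyl glyoxylate
Product: 4 ethyl (2R)-2-hydroxy-4-{[(4-methoxybenzyl)oxy]methyl}pent-4-enoate
Conditions: [Cu((R,R)-t-Bu-box)](SbF6)2 (10 mol %), CH2Cl2, 0 °C to rt
Reagents that add atoms: none
Why: Catalytic enantioselective carbonyl–ene reaction of a 1,1-disubstituted olefin with glyoxylate chelated to the divalent copper bis(oxazoline) complex, whose tert-butyl groups leave one aldehyde face open and so set C8 as R; the hydrogen is taken from the methyl group and not from the inductively deactivated CH2–O group, which gives C10=C14 and keeps C1–O.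

Step 3
Reactants: 4 hydroxy ester
Product: 5 ethyl (2R)-2-[(tert-butyldimethylsilyl)oxy]-4-{[(4-methoxybenzyl)oxy]methyl}pent-4-enoate
Conditions: TBSCl, imidazole, DMF, rt
Reagents that add atoms: tert-butyldimethylsilyl chloride, CC(C)(C)[Si](C)(C)Cl
Why: Standard silylation of a secondary α-hydroxy ester; a silyl ether at O8 is a poor leaving group for the allylmetal of step 9 and is small enough next to C8 to leave the C9 chain as the larger substituent.

Step 4
Reactants: 5 silyloxy ester
Product: 6 (2R)-2-[(tert-butyldimethylsilyl)oxy]-4-{[(4-methoxybenzyl)oxy]methyl}pent-4-enal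
Conditions: i-Bu2AlH (1.1 equiv), CH2Cl2, −78 °C; MeOH, aq. potassium sodium tartrate
Reagents that add atoms: none
Why: Partial reduction of an α-silyloxy ester stops at the aldehyde because the tetrahedral aluminium hemiacetal persists at −78 °C; C8 is not touched and the aldehyde is used at once to avoid epimerisation.

Step 5
Reactants: 6 aldehyde; 7 methyl acrylate
Product: 8 methyl (4R)-4-[(tert-butyldimethylsilyl)oxy]-3-hydroxy-6-{[(4-methoxybenzyl)oxy]methyl}-2-methylidenehept-6-enoate (both C3 epimers)
Conditions: DABCO (1 equiv), methyl acrylate (5 equiv, neat), rt, several days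
Reagents that add atoms: none
Why: Morita–Baylis–Hillman reaction, for which α-alkoxy aldehydes are activated acceptors; the new carbinol centre (C7) is formed without control, which does not matter because it becomes sp2 in step 6.

Step 6
Reactants: 8 Baylis–Hillman adduct
Product: 9 methyl (2Z,4R)-2-(bromomethyl)-4-[(tert-butyldimethylsilyl)oxy]-6-{[(4-methoxybenzyl)oxy]methyl}hepta-2,6-dienoate
Conditions: NBS, Me2S, CH2Cl2, −20 °C; then 8, −20 to 0 °C
Reagents that add atoms: N-bromosuccinimide, O=C1CCC(=O)N1Br
Why: Corey–Kim-type activation of the alcohol as an alkoxysulfonium salt and SN2′ attack of bromide at C13 with allylic transposition; the trisubstituted acrylate forms with C8 trans to the ester (Z), the usual and more stable geometry of such bromides.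

Step 7
Reactants: 10 (2Z)-3-methylpent-2-en-4-yn-1-ol
Product: 11 (2Z)-3-methylpenta-2,4-dien-1-ol
Conditions: H2 (1 atm), Pd/CaCO3 poisoned with Pb(OAc)2, quinoline, EtOAc, rt, stopped after 1 equiv H2
Reagents that add atoms: none
Why: Semihydrogenation of a terminal alkyne over poisoned palladium; the Z trisubstituted olefin of the starting material is not touched, so the C4=C5 geometry is bought and not made.

Step 8
Reactants: 11 (2Z)-dienol
Product: 12 (2Z)-3-methylpenta-2,4-dienal
Conditions: MnO2 (activated, excess), CH2Cl2, 0 °C, dark; filtered and the solution used directly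
Reagents that add atoms: none
Why: Allylic oxidation on neutral MnO2 keeps the Z geometry; the volatile, isomerisation-prone dienal is not concentrated.

Step 9
Reactants: 9 allylic bromide; 12 (2Z)-dienal
Product: 15 cis-lactone carrying O8–TBS and O1–PMB, via allylzinc bromide 13 (not isolated), via syn hydroxy ester 14 (not isolated)
Conditions: Zn dust, sat. aq. NH4Cl/THF, 0 °C to rt; then PPTS (cat.), CH2Cl2, rt
Reagents that add atoms: none
Why: Barbier 2-(alkoxycarbonyl)allylation and lactonisation: the allylzinc adds through C7 in a chair transition state in which C8, cis to CH2Zn, is axial, giving the syn adduct and hence the cis-lactone (C6 and C7); the C7 face is set by C8, whose hydrogen lies in the allyl plane to avoid A(1,3) strain with CH2Zn, the C9 chain standing anti to the incoming aldehyde and the silyloxy group to the side.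

Step 10
Reactants: 15 cis-lactone
Product: 16 8-hydroxy lactone
Conditions: HF·pyridine, pyridine, THF, 0 °C to rt
Reagents that add atoms: none
Why: Fluoride cleavage of the secondary silyl ether under buffered, weakly acidic conditions that leave the PMB ether, the methylene lactone and the position of the lactone unchanged.

Step 11
Reactants: 16 8-hydroxy lactone; 17 angelic acid
Product: 19 O8 angelate of 16, via mixed anhydride 18 (not isolated)
Conditions: 17, 2,4,6-trichlorobenzoyl chloride, Et3N, toluene, rt; then 16, toluene, 80 °C
Reagents that add atoms: none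
Why: Mixed-anhydride (Yamaguchi-type) esterification run without a nucleophilic catalyst: the alcohol attacks the less hindered angeloyl carbonyl, and leaving out DMAP avoids the addition–elimination that turns angelates into tiglates; C8 keeps its configuration.

Step 12
Reactants: 19 angelate
Product: 20 β-phenylsulfonyl lactone (C11 epimers)
Conditions: PhSO2Na, AcOH, EtOH/THF, rt
Reagents that add atoms: sodium benzenesulfinate, [Na+].[O-]S(=O)c1ccccc1
Why: Sulfa-Michael addition of benzenesulfinic acid to the α-methylene lactone only (the α,β-disubstituted angelate does not react); this removes the C11=C13 dipolarophile before the nitrile oxide is made, and the sulfone is inert to the oxidants of steps 13, 14 and 16.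

Step 13
Reactants: 20 masked lactone
Product: 21 C1 allylic alcohol
Conditions: DDQ, CH2Cl2/pH 7 phosphate buffer, 0 °C
Reagents that add atoms: none
Why: Oxidative PMB cleavage; the Z-substituted diene cannot reach the s-cis form needed for cycloaddition to DDQ, and any further oxidation of the freed allylic alcohol would only give the aldehyde wanted next.

Step 14
Reactants: 21 allylic alcohol
Product: 22 C1 enal
Conditions: MnO2, CH2Cl2, rt
Reagents that add atoms: none
Why: Allylic oxidation to the 2-substituted acrolein; O8 is already acylated, so no lactol can form.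

Step 15
Reactants: 22 enal
Product: 23 (E)-aldoxime, the cyclisation precursor with the lactone methylene masked
Conditions: NH2OH·HCl, NaOAc, EtOH/THF, 0 °C
Reagents that add atoms: hydroxylamine hydrochloride, NO.Cl
Why: Oxime condensation at the aldehyde is much faster than conjugate addition to the enal at 0 °C, and the weak acetate base does not eliminate the sulfone.

Step 16
Reactants: 23 aldoxime
Product: 26 sulfone-masked isoxazoline-bridged ten-membered lactone, via hydroximoyl chloride 24 (not isolated), via nitrile oxide 25 (not isolated)
Conditions: aq. NaOCl (buffered to pH 9 with NaHCO3), CH2Cl2, 0 °C to rt; 23 added by syringe pump, final concentration about 1 mM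
Reagents that add atoms: none
Why: Hypochlorite chlorinates the aldoxime to 24, which loses HCl to give nitrile oxide 25, and 25 adds to the terminal C2=C3 bond in a concerted suprafacial [3+2] step (C1 to C2, O to C3). The closest known reaction type is the intramolecular nitrile oxide–olefin cycloaddition used for macrocyclisation to bridged isoxazolines. The isoxazoline closes by the cycloaddition itself, and the ten-membered carbocycle closes in the bridged mode (dipole carbon on the far olefin terminus, so C1, C2 and C3 belong to both rings); the fused mode would give a nine-membered ring against the electronic preference of a monosubstituted olefin. Site selectivity is secured as follows: C11=C13 is masked, C10=C14 is conjugated to the dipole and cannot reach it, and C4=C5 is trisubstituted and would need a seven-membered fused transition state. The new stereocentre is C3: A(1,3) strain across the Z C4=C5 bond keeps H6 in the olefin plane and the cis-lactone holds C8, where the tether starts, under C5, so the dipole reaches the diene from the face that carries C7. On that face the vinyl rotamer turned towards C6 (cisoid about C3–C4) gives 3S with the isoxazoline oxygen outside the new ring, while the transoid rotamer would give 3R with that oxygen pressed against H6 and C7. High dilution suppresses furoxan formation. The rotamer preference is the least secured element of the route and is taken up again below.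

Step 17
Reactants: 26 masked cycloadduct
Product: 27 isoxazoline-bridged ten-membered α-methylene lactone (3S,6S,7R,8R)
Conditions: DBU, CH2Cl2, 0 °C
Reagents that add atoms: none
Why: E1cB elimination of benzenesulfinate from the β-sulfonyl lactone restores C11=C13; both C11 epimers give the same product.

Step 18
Reactants: 27 isoxazoline
Product: 29 β-hydroxy enone, via β-hydroxy imine 28 (not isolated)
Conditions: Mo(CO)6, MeCN/H2O (15:1), 80 °C
Reagents that add atoms: water, O
Why: Reductive N–O cleavage by zerovalent molybdenum and hydrolysis of the imine give the C1 ketone and the C3 alcohol; olefins and esters are not reduced and C3 is not touched.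

Step 19
Reactants: 29 β-hydroxy enone
Product: 30 target (1S,3S,6S,7R,8R)
Conditions: Me4NBH(OAc)3, MeCN/AcOH, −30 to −20 °C
Reagents that add atoms: none
Why: Evans–Saksena directed reduction: the C3 hydroxyl binds boron and delivers hydride to C1 through a chair-like six-membered transition state, giving the 1,3-anti diol (1S from 3S) by 1,2-addition; the reagent does not reduce the methylene lactone or the angelate.

## Compound list

1 | 2-methylprop-2-en-1-ol | CC(=C)CO | starting material
2 | 1-methoxy-4-{[(2-methylprop-2-en-1-yl)oxy]methyl}benzene | CC(=C)COCc1ccc(OC)cc1 | intermediate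
3 | ethyl glyoxylate (ethyl 2-oxoacetate) | CCOC(=O)C=O | starting material
4 | ethyl (2R)-2-hydroxy-4-{[(4-methoxybenzyl)oxy]methyl}pent-4-enoate | CCOC(=O)[C@H](O)CC(=C)COCc1ccc(OC)cc1 | intermediate
5 | ethyl (2R)-2-[(tert-butyldimethylsilyl)oxy]-4-{[(4-methoxybenzyl)oxy]methyl}pent-4-enoate | CCOC(=O)[C@H](O[Si](C)(C)C(C)(C)C)CC(=C)COCc1ccc(OC)cc1 | intermediate
6 | (2R)-2-[(tert-butyldimethylsilyl)oxy]-4-{[(4-methoxybenzyl)oxy]methyl}pent-4-enal | O=C[C@H](O[Si](C)(C)C(C)(C)C)CC(=C)COCc1ccc(OC)cc1 | intermediate
7 | methyl acrylate | C=CC(=O)OC | starting material
8 | methyl (4R)-4-[(tert-butyldimethylsilyl)oxy]-3-hydroxy-6-{[(4-methoxybenzyl)oxy]methyl}-2-methylidenehept-6-enoate, both C3 epimers | C=C(C(=O)OC)C(O)[C@H](O[Si](C)(C)C(C)(C)C)CC(=C)COCc1ccc(OC)cc1 | intermediate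
9 | methyl (2Z,4R)-2-(bromomethyl)-4-[(tert-butyldimethylsilyl)oxy]-6-{[(4-methoxybenzyl)oxy]methyl}hepta-2,6-dienoate | COC(=O)/C(CBr)=C/[C@H](O[Si](C)(C)C(C)(C)C)CC(=C)COCc1ccc(OC)cc1 | intermediate
10 | (2Z)-3-methylpent-2-en-4-yn-1-ol | OC/C=C(/C)C#C | starting material
11 | (2Z)-3-methylpenta-2,4-dien-1-ol | OC/C=C(/C)C=C | intermediate
12 | (2Z)-3-methylpenta-2,4-dienal | O=C/C=C(/C)C=C | intermediate
13 | allylzinc bromide from 9, methyl (2Z,4R)-2-[(bromozincio)methyl]-4-[(tert-butyldimethylsilyl)oxy]-6-{[(4-methoxybenzyl)oxy]methyl}hepta-2,6-dienoate | COC(=O)/C(C[Zn]Br)=C/[C@H](O[Si](C)(C)C(C)(C)C)CC(=C)COCc1ccc(OC)cc1 | intermediate (not isolated)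
14 | methyl (5Z)-3-[(1R)-1-[(tert-butyldimethylsilyl)oxy]-3-{[(4-methoxybenzyl)oxy]methyl}but-3-en-1-yl]-4-hydroxy-6-methyl-2-methylideneocta-5,7-dienoate, C3/C4 syn and configured as C7/C6 of 30 | COC(=O)C(=C)[C@@H]([C@@H](O)/C=C(/C)C=C)[C@H](O[Si](C)(C)C(C)(C)C)CC(=C)COCc1ccc(OC)cc1 | intermediate (not isolated)
15 | (5S)-4-[(1R)-1-[(tert-butyldimethylsilyl)oxy]-3-{[(4-methoxybenzyl)oxy]methyl}but-3-en-1-yl]-5-[(1Z)-2-methylbuta-1,3-dien-1-yl]-3-methylideneoxolan-2-one, H4 and H5 cis | C=C1C(=O)O[C@@H](/C=C(/C)C=C)[C@H]1[C@H](O[Si](C)(C)C(C)(C)C)CC(=C)COCc2ccc(OC)cc2 | intermediate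
16 | (5S)-4-[(1R)-1-hydroxy-3-{[(4-methoxybenzyl)oxy]methyl}but-3-en-1-yl]-5-[(1Z)-2-methylbuta-1,3-dien-1-yl]-3-methylideneoxolan-2-one, H4 and H5 cis | C=C1C(=O)O[C@@H](/C=C(/C)C=C)[C@H]1[C@H](O)CC(=C)COCc2ccc(OC)cc2 | intermediate
17 | angelic acid, (2Z)-2-methylbut-2-enoic acid | C/C=C(/C)C(=O)O | starting material
18 | (2Z)-2-methylbut-2-enoic 2,4,6-trichlorobenzoic anhydride | C/C=C(/C)C(=O)OC(=O)c1c(Cl)cc(Cl)cc1Cl | intermediate (not isolated)
19 | O8 (2Z)-2-methylbut-2-enoate (angelate) of 16, ring and C8 configuration unchanged | C=C1C(=O)O[C@@H](/C=C(/C)C=C)[C@H]1[C@H](OC(=O)/C(C)=C\C)CC(=C)COCc2ccc(OC)cc2 | intermediate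
20 | 19 with the 3-methylidene group replaced by 3-[(phenylsulfonyl)methyl], both C3 (C11) epimers | O=S(=O)(c3ccccc3)CC1C(=O)O[C@@H](/C=C(/C)C=C)[C@H]1[C@H](OC(=O)/C(C)=C\C)CC(=C)COCc2ccc(OC)cc2 | intermediate
21 | 20 with the PMB ether replaced by the free C1 hydroxyl (3-(hydroxymethyl)but-3-en-1-yl side chain) | O=S(=O)(c3ccccc3)CC1C(=O)O[C@@H](/C=C(/C)C=C)[C@H]1[C@H](OC(=O)/C(C)=C\C)CC(=C)CO | intermediate
22 | C1 aldehyde of 21 (3-formylbut-3-en-1-yl side chain) | O=S(=O)(c3ccccc3)CC1C(=O)O[C@@H](/C=C(/C)C=C)[C@H]1[C@H](OC(=O)/C(C)=C\C)CC(=C)C=O | intermediate
23 | (E)-aldoxime of 22, the cyclisation precursor: Z-diene on the cis-lactone, C8 angelate, C11=C13 masked as the sulfone | O=S(=O)(c3ccccc3)CC1C(=O)O[C@@H](/C=C(/C)C=C)[C@H]1[C@H](OC(=O)/C(C)=C\C)CC(=C)/C=N/O | intermediate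
24 | hydroximoyl chloride of 23 (C1 bears Cl) | O=S(=O)(c3ccccc3)CC1C(=O)O[C@@H](/C=C(/C)C=C)[C@H]1[C@H](OC(=O)/C(C)=C\C)CC(=C)C(Cl)=NO | intermediate (not isolated)
25 | C1 nitrile oxide | O=S(=O)(c3ccccc3)CC1C(=O)O[C@@H](/C=C(/C)C=C)[C@H]1[C@H](OC(=O)/C(C)=C\C)CC(=C)C#[N+][O-] | intermediate (not isolated)
26 | (3S,4Z,6S,7R,8R) ten-membered lactone with the C1=N–O–C3 isoxazoline bridge, C8 angelate and 11-[(phenylsulfonyl)methyl] group, C11 epimers | O=S(=O)(c4ccccc4)CC1C(=O)O[C@H]2/C=C(/C)[C@@H]3CC(=NO3)C(=C)C[C@@H](OC(=O)/C(C)=C\C)[C@@H]12 | intermediate
27 | (3S,4Z,6S,7R,8R) isoxazoline-bridged ten-membered α-methylene lactone, C8 angelate | C=C1C(=O)O[C@H]2/C=C(/C)[C@@H]3CC(=NO3)C(=C)C[C@@H](OC(=O)/C(C)=C\C)[C@@H]12 | intermediate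
28 | (3S)-3-hydroxy C1 imine of the ten-membered lactone | C=C1C(=O)O[C@H]2/C=C(/C)[C@@H](O)CC(=N)C(=C)C[C@@H](OC(=O)/C(C)=C\C)[C@@H]12 | intermediate (not isolated)
29 | (3S,4Z,6S,7R,8R)-8-angeloyloxy-3-hydroxy-1-oxogermacra-4,10(14),11(13)-trien-12,6-olide | C=C1C(=O)O[C@H]2/C=C(/C)[C@@H](O)CC(=O)C(=C)C[C@@H](OC(=O)/C(C)=C\C)[C@@H]12 | intermediate
30 | (1S,3S,4Z,6S,7R,8R)-8-angeloyloxy-1,3-dihydroxygermacra-4,10(14),11(13)-trien-12,6-olide | C=C1C(=O)O[C@H]2/C=C(/C)[C@@H](O)C[C@H](O)C(=C)C[C@@H](OC(=O)/C(C)=C\C)[C@@H]12 | target

## Step count and least certain steps

Total step count: 19. Longest linear sequence: 17 steps (steps 1 to 6 and 9 to 19).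

Step 16 (key step). What is most likely to go wrong: the ten-membered bridged closure is slow, so dimerisation and oligomerisation of nitrile oxide 25 can take over. Material that does cyclise may close through the transoid vinyl rotamer (wrong face at C3) or on the nearer C4=C5 bond. Fallback: the dipole is changed from a nitrile oxide to a silyl nitronate, which does not dimerise and can be held and warmed at high dilution. It sets out from allylic alcohol 21. Bromination (CBr4, PPh3, CH2Cl2, 0 °C) gives the allylic bromide F1. Displacement with NaNO2 (DMF, urea, −20 °C) gives the primary allylic nitro compound F2. Silylation (Me3SiCl, i-Pr2NEt, benzene, about 1 mM, rt to 60 °C) forms the silyl nitronate, whose intramolecular cycloaddition to C2=C3 gives the bridged N-(trimethylsilyloxy)isoxazolidine F3. Catalytic TsOH then eliminates the silanol, and the route is rejoined at 26. The nitronate carbon is trigonal and its nitrogen carries a bulky group, so it approaches the vinyl group differently from the linear nitrile oxide; this gives a second chance at the C3 face.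

Step 9. What is most likely to go wrong: erosion of the facial preference at C7, giving both cis-lactones, because the zinc transition state in water is loose. Z to E leakage of 12 and reductive loss of the C8 silyloxy group from 13 can add to this. Fallback: allylboration in place of the Barbier reaction. It sets out from bromide 9. Palladium-catalysed borylation (B2pin2, Pd2(dba)3, toluene, 50 °C) gives the allylboronate F4, with boron on C13 and C8 still trans to the ester. F4 and 12 with Sc(OTf)3 (cat.) in toluene at −20 °C to rt react through a compact boron-centred chair, and the resulting borate lactonises. The route is rejoined at 15.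

Step 18. What is most likely to go wrong: dehydration of the β-hydroxy enone (loss of the C3 hydroxyl to give a cross-conjugated dienone) and slow hydrolysis of the bridgehead imine during prolonged heating. Fallback: the order of the last steps is changed so that a low-temperature one-electron reductant can be used. It sets out from the still masked cycloadduct 26. SmI2 (THF, −78 to 0 °C) cleaves the N–O bond, and aqueous B(OH)3 hydrolyses the imine to the masked β-hydroxy enone F5; the sulfone keeps the lactone safe from the reductant. Me4NBH(OAc)3 then gives the masked anti diol F6, and DBU restores C11=C13 last. The route is rejoined at 30.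

Step 19. What is most likely to go wrong: poor anti selectivity, because the ten-membered ring may not allow the chair-like internal hydride delivery, and some conjugate reduction. Fallback: reagent control in place of substrate direction. It sets out from 29. Silylation (Et3SiCl, imidazole, DMF, 0 °C) gives the 3-O-triethylsilyl enone F7. Reduction with catecholborane and (R)-2-methyl-CBS-oxazaborolidine (toluene, −78 °C), with the 2-substituted vinyl group as the large substituent, should give the (1S) allylic alcohol F8. HF·pyridine removes the silyl group, and the route is rejoined at 30.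

## Further compounds

F1 | step 16 | allylic bromide from 21 (3-(bromomethyl)but-3-en-1-yl side chain) | O=S(=O)(c3ccccc3)CC1C(=O)O[C@@H](/C=C(/C)C=C)[C@H]1[C@H](OC(=O)/C(C)=C\C)CC(=C)CBr
F2 | step 16 | primary allylic nitro compound (3-(nitromethyl)but-3-en-1-yl side chain) | O=S(=O)(c3ccccc3)CC1C(=O)O[C@@H](/C=C(/C)C=C)[C@H]1[C@H](OC(=O)/C(C)=C\C)CC(=C)C[N+](=O)[O-]
F3 | step 16 | bridged N-(trimethylsilyloxy)isoxazolidine, the C1-saturated precursor of 26, C1 and C11 epimers | O=S(=O)(c4ccccc4)CC1C(=O)O[C@H]2/C=C(/C)[C@@H]3CC(N(O[Si](C)(C)C)O3)C(=C)C[C@@H](OC(=O)/C(C)=C\C)[C@@H]12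
F4 | step 9 | methyl (2E,4R)-4-[(tert-butyldimethylsilyl)oxy]-6-{[(4-methoxybenzyl)oxy]methyl}-2-[(4,4,5,5-tetramethyl-1,3,2-dioxaborolan-2-yl)methyl]hepta-2,6-dienoate | COC(=O)/C(CB1OC(C)(C)C(C)(C)O1)=C/[C@H](O[Si](C)(C)C(C)(C)C)CC(=C)COCc2ccc(OC)cc2
F5 | step 18 | sulfone-masked β-hydroxy enone (29 with 11-[(phenylsulfonyl)methyl] in place of C11=C13) | O=S(=O)(c4ccccc4)CC1C(=O)O[C@H]2/C=C(/C)[C@@H](O)CC(=O)C(=C)C[C@@H](OC(=O)/C(C)=C\C)[C@@H]12
F6 | step 18 | sulfone-masked anti diol (30 with 11-[(phenylsulfonyl)methyl] in place of C11=C13) | O=S(=O)(c4ccccc4)CC1C(=O)O[C@H]2/C=C(/C)[C@@H](O)C[C@H](O)C(=C)C[C@@H](OC(=O)/C(C)=C\C)[C@@H]12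
F7 | step 19 | 3-O-triethylsilyl ether of 29 | C=C1C(=O)O[C@H]2/C=C(/C)[C@@H](O[Si](CC)(CC)CC)CC(=O)C(=C)C[C@@H](OC(=O)/C(C)=C\C)[C@@H]12
F8 | step 19 | 3-O-triethylsilyl ether of 30 | C=C1C(=O)O[C@H]2/C=C(/C)[C@@H](O[Si](CC)(CC)CC)C[C@H](O)C(=C)C[C@@H](OC(=O)/C(C)=C\C)[C@@H]12
A1 | alternative 1 | ten-membered 4Z,1(10)E-dienone with C6 ketone, 3-O-TBS and 8-O-PMB groups | O=C1/C=C(/C)[C@@H](O[Si](C)(C)C(C)(C)C)C/C=C(\C)C[C@@H](OCc2ccc(OC)cc2)C1
A2 | alternative 2 | 1,3-bis(tert-butyldimethylsilyl) ether of 30 | C=C1C(=O)O[C@H]2/C=C(/C)[C@@H](O[Si](C)(C)C(C)(C)C)C[C@H](O[Si](C)(C)C(C)(C)C)C(=C)C[C@@H](OC(=O)/C(C)=C\C)[C@@H]12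
A3 | alternative 3 | 8-hydroxy cis-fused α-methylene lactone with 1,3-bis(tert-butyldimethylsilyl) ethers | C=C1C(=O)O[C@H]2/C=C(/C)[C@@H](O[Si](C)(C)C(C)(C)C)C[C@H](O[Si](C)(C)C(C)(C)C)C(=C)C[C@@H](O)[C@@H]12
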